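The runs were generated by integration on assumed constants, and the scatter is random.

Each product costs one starting material and one coupling partner, whatever happens on the way. In the noon run the coupling partner, at 0.100 M, is less than the 0.360 M of starting material. It is the limiting reagent and caps product at 27.8% of the starting material charged.

| flask | starting material | coupling partner | time |
|---|---|---|---|
| dusk | 0.0500 M | 0.100 M |  |
| summer | 0.0500 M | 0.150 M |  |
| midnight | 0.150 M | 0.100 M |  |
| noon | 0.360 M | 0.100 M | 26 min |

| run | time / min | [product] / M |
|---|---|---|
| dusk run | 3.2 | 0.0113 |
| dusk run | 6.5 | 0.0184 |
| dusk run | 9.8 | 0.0247 |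
| dusk run | 13 | 0.0289 |
| dusk run | 16 | 0.0326 |
| dusk run | 20 | 0.0355 |
| dusk run | 23 | 0.0369 |
| dusk run | 26 | 0.0391 |
| summer run | 3.2 | 0.0160 |
| summer run | 6.5 | 0.0266 |
| summer run | 9.8 | 0.0342 |
| summer run | 13 | 0.0384 |
| summer run | 16 | 0.0420 |
| summer run | 20 | 0.0446 |
| summer run | 23 | 0.0459 |
| summer run | 26 | 0.0467 |
| midnight run | 3.2 | 0.0212 |
| midnight run | 6.5 | 0.0351 |
| midnight run | 9.8 | 0.0451 |
| midnight run | 13 | 0.0521 |
| midnight run | 16 | 0.0581 |
| midnight run | 20 | 0.0633 |
| midnight run | 23 | 0.0662 |
| midnight run | 26 | 0.0688 |

(scatter of a reading: 3 × 10⁻⁴ M)

* the power of [starting material] that the first rate follows, about the charge of the dusk run; measure it at two percent of starting material made into product (one fixed amount of product, the same in the runs compared)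
* the power of [coupling partner] that the first rate follows, about the charge of the dusk run; measure it at two percent of starting material made into product
* product in the noon run at 26 min, as a share of the starting material charged

- Overall: starting material + coupling partner -> product.
- Constant volume, constant temperature.
- Readings of a species count what is bound in complexes too.
- "The second partner" is coupling partner.
- An order is taken over about fifteen percent of the charge, up and down.

My own reckoning follows the noon run in slow motion. Early on, the product made depends on the charge of starting material. At 3.2 min the midnight run holds 0.0212 M of product and the dusk run 0.0113 M, which gives an exponent across their charges: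

n = ln(0.0212 / 0.0113) / ln(0.150 / 0.0500) = 0.573

In the middle, the noon run keeps starting material over: 0.260 M of it remains even at the cap. Coupling partner should therefore fall in a pseudo-first-order way. This suggests counting the turns of the partner, the logarithm of its charge over that charge minus the product made. The midnight run, where starting material falls by the product made, gives at 26 min:

turns = ln(0.100 / (0.100 − 0.0688)) = 1.16

Towards the end, this reckoning lets turns scale with the charge by the exponent n and bends product over towards the cap:

noon turns = 1.16 × (0.360 / 0.150)^0.573 = 1.92

share = 27.8% × (1 − e^(−1.92)) = 23.7%

The forecast says 0.76 for the order in starting material, 0.95 for the order in coupling partner and 21% for the noon share, reasoning that “rate rises less than proportionally with starting material”. Its share is lower than mine.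

The simulation gives 0.67, 1.1 and 23.3%.

    2 coupling partner ⇌ reagent dimer, settled at all times (177.0 M⁻¹)
    starting material + reagent dimer → product + coupling partner (4.026 M⁻¹ min⁻¹)
    2 starting material ⇌ idle substrate dimer, settled at all times (24.50 M⁻¹)
    2 coupling partner → lost reagent (2.970 M⁻¹ min⁻¹)

The order in starting material lies below one because two starting material join to idle substrate dimer: the dusk charge shows 0.67 with that joining and 1.0 without it. In the noon run the turns come to 1.82, against 1.16 in the midnight run, an exponent of 0.512 between those charges. The simulated noon run without that joining reaches 26.9%, which is 3.49 turns.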